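**Retrosynthetic overview**

- The strategy rests on the chain N(secondary amine)–CH2–CH2–CH2–NH–C(=O)–CH2 of the target. It is the opened form of a 2-substituted 5,6-dihydro-4H-1,3-oxazine: ring O1 becomes the amide oxygen, C2 the amide carbon, N3 the amide nitrogen, and C6 the methylene on the secondary amine nitrogen.
- Key disconnection: the N–C6 bond, made by opening oxazine 6 with the acidic N–H of 2-nitrobenzenesulfonamide 13. Thiolate removal of the sulfonyl group and one hydrogenolysis (carbamate and four benzyl ethers) then finish the synthesis.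
- Sulfonamide 13 comes from mono-Boc-butanediamine 7 and aldehyde 8 by reductive amination, acylation with the benzylated acid 3, and exchange of Boc for the nitrobenzenesulfonyl group. The sulfonamide N–H is installed last so that it is not present during the reductive amination and the acylation.
- Oxazine 6 comes from acid 3 and 3-aminopropan-1-ol by amidation and cyclodehydration.
- Rings: both catechol rings are bought. The only ring made is the dihydro-oxazine (step 4), and it is opened again in the key step.

Key step: step 9

Remark: the target has no stereocentre and is drawn as the free base. The last step should deliver it as the dihydrochloride, and the compound list gives the neutral structure.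

**Route**

Step 1
Reactants: 1 3-(3,4-dihydroxyphenyl)propanoic acid
Product: 2 benzyl 3-[3,4-bis(benzyloxy)phenyl]propanoate
Conditions: BnBr (3.5 equiv), K2CO3 (4 equiv), DMF, 60 °C, N2
Reagents that add atoms: benzyl bromide, BrCc1ccccc1
Why: Williamson O-alkylation of both phenoxides and of the carboxylate should give the tribenzyl compound, with air excluded to protect the catechol.

Step 2
Reactants: 2 benzyl 3-[3,4-bis(benzyloxy)phenyl]propanoate
Product: 3 3-[3,4-bis(benzyloxy)phenyl]propanoic acid
Conditions: NaOH (2 M aq), THF/MeOH, 50 °C; then 1 M HCl to pH 2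
Reagents that add atoms: sodium hydroxide (its oxygen becomes the acid O–H oxygen), [Na+].[OH-]
Why: Saponification should cleave only the benzyl ester, since the aryl benzyl ethers are inert to hydroxide.

Step 3
Reactants: 3 3-[3,4-bis(benzyloxy)phenyl]propanoic acid; 4 3-aminopropan-1-ol
Product: 5 3-[3,4-bis(benzyloxy)phenyl]-N-(3-hydroxypropyl)propanamide
Conditions: EDC·HCl, HOBt, CH2Cl2, 0 °C to rt
Reagents that add atoms: none
Why: Carbodiimide amidation through the benzotriazolyl ester should acylate the amine and leave the much less nucleophilic primary alcohol free.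

Step 4
Reactants: 5 3-[3,4-bis(benzyloxy)phenyl]-N-(3-hydroxypropyl)propanamide
Product: 6 2-{2-[3,4-bis(benzyloxy)phenyl]ethyl}-5,6-dihydro-4H-1,3-oxazine
Conditions: PPh3, DIAD, THF, 0 °C to rt; chromatography on Et3N-deactivated silica, stored dry
Reagents that add atoms: none
Why: Mitsunobu cyclodehydration, in which the amide oxygen displaces the alkoxyphosphonium group of the primary alcohol in a 6-exo-tet closure, is an established route from N-(3-hydroxypropyl)amides to dihydro-oxazines.

Step 5
Reactants: 7 tert-butyl N-(4-aminobutyl)carbamate; 8 benzyl N-(3-oxopropyl)carbamate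
Product: 10 benzyl N-[3-({4-[(tert-butoxycarbonyl)amino]butyl}amino)propyl]carbamate, via aldimine 9 (not isolated)
Conditions: 7 (1.5 equiv), MeOH, 3 Å MS, rt; then NaBH4, 0 °C
Reagents that add atoms: none
Why: Stepwise reductive amination (imine formed first with the amine in excess, then borohydride reduction) should hold back double alkylation of the primary amine.

Step 6
Reactants: 10 benzyl N-[3-({4-[(tert-butoxycarbonyl)amino]butyl}amino)propyl]carbamate; 3 3-[3,4-bis(benzyloxy)phenyl]propanoic acid
Product: 11 benzyl N-[3-({3-[3,4-bis(benzyloxy)phenyl]propanoyl}{4-[(tert-butoxycarbonyl)amino]butyl}amino)propyl]carbamate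
Conditions: EDC·HCl, HOBt, CH2Cl2, rt
Reagents that add atoms: none
Why: Carbodiimide amidation should acylate the only basic nitrogen, the secondary amine, since both carbamate nitrogens are non-nucleophilic.

Step 7
Reactants: 11 benzyl N-[3-({3-[3,4-bis(benzyloxy)phenyl]propanoyl}{4-[(tert-butoxycarbonyl)amino]butyl}amino)propyl]carbamate
Product: 12 benzyl N-[3-((4-aminobutyl){3-[3,4-bis(benzyloxy)phenyl]propanoyl}amino)propyl]carbamate hydrochloride
Conditions: HCl (4 M in 1,4-dioxane), CH2Cl2, rt; evaporation, trituration with Et2O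
Reagents that add atoms: hydrogen chloride, Cl
Why: Acidolysis of the tert-butyl carbamate with anhydrous HCl should leave the benzyl carbamate, the aryl benzyl ethers and the amide untouched.

Step 8
Reactants: 12 benzyl N-[3-((4-aminobutyl){3-[3,4-bis(benzyloxy)phenyl]propanoyl}amino)propyl]carbamate hydrochloride
Product: 13 benzyl N-[3-({3-[3,4-bis(benzyloxy)phenyl]propanoyl}{4-[(2-nitrophenyl)sulfonylamino]butyl}amino)propyl]carbamate
Conditions: 2-nitrobenzenesulfonyl chloride (1.05 equiv), Et3N (2.5 equiv), CH2Cl2, 0 °C
Reagents that add atoms: 2-nitrobenzenesulfonyl chloride, O=S(=O)(Cl)c1ccccc1[N+](=O)[O-]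
Why: Sulfonylation of the freed primary amine with a near-stoichiometric amount of the chloride at low temperature should stop at the mono-sulfonamide that carries the acidic N–H needed next.

Step 9
Reactants: 13 benzyl N-[3-({3-[3,4-bis(benzyloxy)phenyl]propanoyl}{4-[(2-nitrophenyl)sulfonylamino]butyl}amino)propyl]carbamate; 6 2-{2-[3,4-bis(benzyloxy)phenyl]ethyl}-5,6-dihydro-4H-1,3-oxazine
Product: 14 benzyl N-{3-[{3-[3,4-bis(benzyloxy)phenyl]propanoyl}(4-{[3-({3-[3,4-bis(benzyloxy)phenyl]propanoyl}amino)propyl][(2-nitrophenyl)sulfonyl]amino}butyl)amino]propyl}carbamate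
Conditions: 6 (1.5 equiv, syringe pump over 8 h), dry sulfolane (1 M in 13), 4 Å MS, 135 °C, Ar; then 135 °C, 12 h
Reagents that add atoms: none
Why: Proposed new method: the 2-nitrobenzenesulfonamide N–H of 13, the only N–H in either partner acidic enough to do so, should transfer its proton to the imidate nitrogen of 6, and the sulfonamidate of the resulting ion pair should attack the O–CH2 carbon (C6) of the oxazinium ion in an SN2 step that breaks the C6–O bond and releases the neutral secondary amide, so that the N–C bond and the amide arise together and nothing is split off. The closest known reaction types are the opening of 2-oxazolines at C5 by acidic pronucleophiles (thiophenols, carboxylic acids) and the SN2 propagation step of the cationic ring-opening polymerisation of 2-substituted 5,6-dihydro-4H-1,3-oxazines, in which a neutral imidate nitrogen plays the part given here to the far more nucleophilic sulfonamidate. No ring is closed (the six-membered imidate ring is opened) and no stereocentre is formed. The step needs attack at C6 and not at C2, which should hold because addition at C2 gives a tetrahedral adduct that can only revert (its collapse would have to give an N-sulfonyl amidinium ion), whereas opening at C6 is made irreversible by the gain of the amide carbonyl. It also needs a single alkylation and no chain growth of 6: the product sulfonamide has no N–H, the amide and carbamate N–H groups are too weakly acidic to form the ion pair, and 6 is added slowly and without external strong acid, since such an acid would raise the oxazinium concentration without raising the ion-pair product fixed by the sulfonamide equilibrium and would therefore favour only oligomerisation. The lower ring strain of the oxazine compared with an oxazoline is met by the high temperature, the high concentration and the polar, non-nucleophilic solvent.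

Step 10
Reactants: 14 benzyl N-{3-[{3-[3,4-bis(benzyloxy)phenyl]propanoyl}(4-{[3-({3-[3,4-bis(benzyloxy)phenyl]propanoyl}amino)propyl][(2-nitrophenyl)sulfonyl]amino}butyl)amino]propyl}carbamate
Product: 15 benzyl N-{3-[{3-[3,4-bis(benzyloxy)phenyl]propanoyl}(4-{[3-({3-[3,4-bis(benzyloxy)phenyl]propanoyl}amino)propyl]amino}butyl)amino]propyl}carbamate
Conditions: PhSH (2 equiv), K2CO3 (3 equiv), DMF, rt; chromatography to remove all sulfur-containing material
Reagents that add atoms: none
Why: Fukuyama denosylation (ipso-substitution by thiolate through a Meisenheimer adduct, then loss of sulfur dioxide) should free the secondary amine without touching the amides, the carbamate or the benzyl ethers.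

Step 11
Reactants: 15 benzyl N-{3-[{3-[3,4-bis(benzyloxy)phenyl]propanoyl}(4-{[3-({3-[3,4-bis(benzyloxy)phenyl]propanoyl}amino)propyl]amino}butyl)amino]propyl}carbamate
Product: 16 kukoamine B, N-{3-[(4-{(3-aminopropyl)[3-(3,4-dihydroxyphenyl)propanoyl]amino}butyl)amino]propyl}-3-(3,4-dihydroxyphenyl)propanamide
Conditions: H2 (1 atm), Pd/C (10 wt %), MeOH, aq HCl (2.2 equiv), rt; product collected as the dihydrochloride
Reagents that add atoms: none
Why: Catalytic hydrogenolysis should cleave the four benzylic C–O bonds of the ethers and that of the carbamate (which then loses carbon dioxide) in one operation, and the acid should keep the amines protonated so that they do not poison the catalyst and the catechols do not oxidise.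

**Compound list**

1 | 3-(3,4-dihydroxyphenyl)propanoic acid | O=C(O)CCc1ccc(O)c(O)c1 | starting material
2 | benzyl 3-[3,4-bis(benzyloxy)phenyl]propanoate | O=C(OCc1ccccc1)CCc1ccc(OCc2ccccc2)c(OCc2ccccc2)c1 | intermediate
3 | 3-[3,4-bis(benzyloxy)phenyl]propanoic acid | O=C(O)CCc1ccc(OCc2ccccc2)c(OCc2ccccc2)c1 | intermediate
4 | 3-aminopropan-1-ol | NCCCO | starting material
5 | 3-[3,4-bis(benzyloxy)phenyl]-N-(3-hydroxypropyl)propanamide | O=C(NCCCO)CCc1ccc(OCc2ccccc2)c(OCc2ccccc2)c1 | intermediate
6 | 2-{2-[3,4-bis(benzyloxy)phenyl]ethyl}-5,6-dihydro-4H-1,3-oxazine | C1CN=C(CCc2ccc(OCc3ccccc3)c(OCc3ccccc3)c2)OC1 | intermediate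
7 | tert-butyl N-(4-aminobutyl)carbamate | CC(C)(C)OC(=O)NCCCCN | starting material
8 | benzyl N-(3-oxopropyl)carbamate | O=CCCNC(=O)OCc1ccccc1 | starting material
9 | benzyl N-[3-({4-[(tert-butoxycarbonyl)amino]butyl}imino)propyl]carbamate (aldimine) | CC(C)(C)OC(=O)NCCCCN=CCCNC(=O)OCc1ccccc1 | intermediate (not isolated)
10 | benzyl N-[3-({4-[(tert-butoxycarbonyl)amino]butyl}amino)propyl]carbamate | CC(C)(C)OC(=O)NCCCCNCCCNC(=O)OCc1ccccc1 | intermediate
11 | benzyl N-[3-({3-[3,4-bis(benzyloxy)phenyl]propanoyl}{4-[(tert-butoxycarbonyl)amino]butyl}amino)propyl]carbamate | CC(C)(C)OC(=O)NCCCCN(CCCNC(=O)OCc1ccccc1)C(=O)CCc1ccc(OCc2ccccc2)c(OCc2ccccc2)c1 | intermediate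
12 | benzyl N-[3-((4-aminobutyl){3-[3,4-bis(benzyloxy)phenyl]propanoyl}amino)propyl]carbamate hydrochloride | Cl.NCCCCN(CCCNC(=O)OCc1ccccc1)C(=O)CCc1ccc(OCc2ccccc2)c(OCc2ccccc2)c1 | intermediate
13 | benzyl N-[3-({3-[3,4-bis(benzyloxy)phenyl]propanoyl}{4-[(2-nitrophenyl)sulfonylamino]butyl}amino)propyl]carbamate | O=C(OCc1ccccc1)NCCCN(CCCCNS(=O)(=O)c1ccccc1[N+](=O)[O-])C(=O)CCc1ccc(OCc2ccccc2)c(OCc2ccccc2)c1 | intermediate
14 | benzyl N-{3-[{3-[3,4-bis(benzyloxy)phenyl]propanoyl}(4-{[3-({3-[3,4-bis(benzyloxy)phenyl]propanoyl}amino)propyl][(2-nitrophenyl)sulfonyl]amino}butyl)amino]propyl}carbamate | O=C(OCc1ccccc1)NCCCN(CCCCN(CCCNC(=O)CCc1ccc(OCc2ccccc2)c(OCc2ccccc2)c1)S(=O)(=O)c1ccccc1[N+](=O)[O-])C(=O)CCc1ccc(OCc2ccccc2)c(OCc2ccccc2)c1 | intermediate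
15 | benzyl N-{3-[{3-[3,4-bis(benzyloxy)phenyl]propanoyl}(4-{[3-({3-[3,4-bis(benzyloxy)phenyl]propanoyl}amino)propyl]amino}butyl)amino]propyl}carbamate | O=C(OCc1ccccc1)NCCCN(CCCCNCCCNC(=O)CCc1ccc(OCc2ccccc2)c(OCc2ccccc2)c1)C(=O)CCc1ccc(OCc2ccccc2)c(OCc2ccccc2)c1 | intermediate
16 | kukoamine B | NCCCN(CCCCNCCCNC(=O)CCc1ccc(O)c(O)c1)C(=O)CCc1ccc(O)c(O)c1 | target

**Step count**

Total: 11 steps. Longest linear sequence: 8 steps (1 → 2 → 3 → 11 → 12 → 13 → 14 → 15 → 16, that is steps 1, 2, 6, 7, 8, 9, 10 and 11).

**Steps most likely to fail**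

1. Step 9 (proposed new method). The proton transfer and SN2 sequence may be too slow below the temperature at which the oxazine grows chains on itself, or a second oxazine may insert before the sulfonamidate closes the sequence. The fallback uses known chemistry and sets out from 13. Fukuyama alkylation of 13 with tert-butyl N-(3-bromopropyl)carbamate (Cs2CO3, DMF, 50 °C) should give benzyl N-{3-[{3-[3,4-bis(benzyloxy)phenyl]propanoyl}(4-{[3-(tert-butoxycarbonylamino)propyl][(2-nitrophenyl)sulfonyl]amino}butyl)amino]propyl}carbamate F1. HCl in 1,4-dioxane should then give the primary amine hydrochloride F2. Carbodiimide amidation of the primary amine hydrochloride F2 with acid 3 (EDC·HCl, HOBt, Et3N, CH2Cl2) comes back to the route at 14.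

2. Step 5. The primary amine may be alkylated twice, and the aldehyde may lose its carbamate by β-elimination before the imine forms. The fallback sets out from 7. Sulfonylation (2-nitrobenzenesulfonyl chloride, Et3N, CH2Cl2) should give tert-butyl N-{4-[(2-nitrophenyl)sulfonylamino]butyl}carbamate F3. A Fukuyama–Mitsunobu alkylation with commercial benzyl N-(3-hydroxypropyl)carbamate (PPh3, DIAD, THF) should give benzyl N-[3-({4-[(tert-butoxycarbonyl)amino]butyl}[(2-nitrophenyl)sulfonyl]amino)propyl]carbamate F4, in which a second alkylation is impossible. Thiolate cleavage (PhSH, K2CO3, DMF) comes back to the route at 10.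

3. Step 4. The imidate ring may be opened hydrolytically during separation from the phosphine oxide, or the closure may stall at the alkoxyphosphonium stage. The fallback sets out from 5 and replaces the redox dehydration by a sulfonate displacement. Mesylation (MsCl, Et3N, CH2Cl2, 0 °C) should give 3-({3-[3,4-bis(benzyloxy)phenyl]propanoyl}amino)propyl methanesulfonate F5. Warming with DBU in MeCN at 60 °C should close the ring through the amide oxygen and comes back to the route at 6, with only water-soluble salts to remove.

**Further compounds**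

F1 | step 9 | benzyl N-{3-[{3-[3,4-bis(benzyloxy)phenyl]propanoyl}(4-{[3-(tert-butoxycarbonylamino)propyl][(2-nitrophenyl)sulfonyl]amino}butyl)amino]propyl}carbamate | CC(C)(C)OC(=O)NCCCN(CCCCN(CCCNC(=O)OCc1ccccc1)C(=O)CCc1ccc(OCc2ccccc2)c(OCc2ccccc2)c1)S(=O)(=O)c1ccccc1[N+](=O)[O-]
F2 | step 9 | benzyl N-{3-[(4-{(3-aminopropyl)[(2-nitrophenyl)sulfonyl]amino}butyl){3-[3,4-bis(benzyloxy)phenyl]propanoyl}amino]propyl}carbamate hydrochloride | Cl.NCCCN(CCCCN(CCCNC(=O)OCc1ccccc1)C(=O)CCc1ccc(OCc2ccccc2)c(OCc2ccccc2)c1)S(=O)(=O)c1ccccc1[N+](=O)[O-]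
F3 | step 5 | tert-butyl N-{4-[(2-nitrophenyl)sulfonylamino]butyl}carbamate | CC(C)(C)OC(=O)NCCCCNS(=O)(=O)c1ccccc1[N+](=O)[O-]
F4 | step 5 | benzyl N-[3-({4-[(tert-butoxycarbonyl)amino]butyl}[(2-nitrophenyl)sulfonyl]amino)propyl]carbamate | CC(C)(C)OC(=O)NCCCCN(CCCNC(=O)OCc1ccccc1)S(=O)(=O)c1ccccc1[N+](=O)[O-]
F5 | step 4 | 3-({3-[3,4-bis(benzyloxy)phenyl]propanoyl}amino)propyl methanesulfonate | CS(=O)(=O)OCCCNC(=O)CCc1ccc(OCc2ccccc2)c(OCc2ccccc2)c1
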